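**Retrosynthetic overview**

1. Ring numbering: C1 carries the 3-(benzoyloxy)prop-1-en-2-yl group, C2 is CH, C3 bears the free hydroxyl (O3), C4 the methyl group, C5 is CH, C6 bears the isobutyrate (O6). The strategy rests on this para-dioxygenated ring: O3–C3–C4(CH3)–C5–C6–O6 is the skeleton of a 4-methyl-2-silyloxyfuran (ring oxygen → O3, silyloxy oxygen → O6), and C1–C2 is the triple bond of an ynone whose carbonyl carbon becomes the alkene carbon on C1.
2. Target ⇒ acetal removal at O3 ⇒ isobutyrylation of O6 ⇒ desilylation of O6 ⇒ methylenation of the ketone ⇒ protection of O3 ⇒ aryl ketone with free O3–H and silylated O6.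
3. That ketone ⇒ [4+2] cycloaddition of 4-methyl-2-(triisopropylsilyloxy)furan with 2-oxobut-3-yn-1-yl benzoate (bonds C1–C6 and C2–C3), opening of the oxygen bridge and aromatization. The benzene ring is the only ring made and it arises here from the furan.
4. Furan ⇐ 4-methyl-2(5H)-furanone by one silylation; ynone ⇐ O-benzoylglycolyl chloride + bis(trimethylsilyl)acetylene ⇐ glycolic acid + benzoyl chloride.

Key step: step 6

Remark: the target has no stereocentre. The only chiral species on the route, cycloadduct 10, is racemic and transient.

**Route**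

Step 1
Reactants: 1 glycolic acid; 2 benzoyl chloride
Product: 3 2-(benzoyloxy)acetic acid
Conditions: pyridine, CH2Cl2, 0 °C → rt; then 1 M HCl
Reagents that add atoms: none
Why: O-acylation of the hydroxyl group by the acid chloride with pyridine as base and acyl-transfer agent (Einhorn variant of the Schotten–Baumann reaction); any mixed anhydride formed at the carboxyl group should be hydrolysed in the acidic aqueous work-up.

Step 2
Reactants: 3 2-(benzoyloxy)acetic acid
Product: 4 2-(benzoyloxy)acetyl chloride
Conditions: (COCl)2, DMF (cat.), CH2Cl2, 0 °C → rt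
Reagents that add atoms: oxalyl chloride, O=C(Cl)C(=O)Cl
Why: DMF-catalysed (Vilsmeier-type) conversion of a carboxylic acid into its chloride under neutral, gas-releasing conditions that should leave the benzoate untouched.

Step 3
Reactants: 4 2-(benzoyloxy)acetyl chloride; 5 bis(trimethylsilyl)acetylene
Product: 6 2-oxo-4-(trimethylsilyl)but-3-yn-1-yl benzoate
Conditions: AlCl3, CH2Cl2, 0 °C; ice/dilute HCl quench
Reagents that add atoms: none
Why: Friedel–Crafts-type acylative ipso-desilylation of a silylalkyne, in which the β-silyl-stabilised vinyl cation directs the acylium ion to the silicon-bearing carbon and the resulting ynone is too electron-poor to be acylated a second time.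

Step 4
Reactants: 6 2-oxo-4-(trimethylsilyl)but-3-yn-1-yl benzoate
Product: 7 2-oxobut-3-yn-1-yl benzoate
Conditions: Na2B4O7 (0.01 M aq.), MeOH, rt, short contact time
Reagents that add atoms: none
Why: Base-catalysed protodesilylation of the activated C(sp)–Si bond of a silyl ynone; the weakly basic borate buffer is chosen so that the benzoate and the liberated Michael acceptor should survive.

Step 5
Reactants: 8 4-methyl-2(5H)-furanone
Product: 9 4-methyl-2-(triisopropylsilyloxy)furan
Conditions: i-Pr3SiOTf, Et3N, CH2Cl2, 0 °C
Reagents that add atoms: triisopropylsilyl trifluoromethanesulfonate, CC(C)[Si](OS(=O)(=O)C(F)(F)F)(C(C)C)C(C)C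
Why: Soft enolisation (silyl dienol ether formation): O-silylation of the lactone carbonyl followed by removal of a C5 proton by the amine, which is preferred over loss of a methyl proton because it creates the aromatic furan.

Step 6
Reactants: 9 4-methyl-2-(triisopropylsilyloxy)furan; 7 2-oxobut-3-yn-1-yl benzoate
Product: 11 2-[5-hydroxy-4-methyl-2-(triisopropylsilyloxy)phenyl]-2-oxoethyl benzoate, via 7-oxanorbornadiene cycloadduct 10 (not isolated)
Conditions: PhMe, 0 °C → rt; SiO2 on work-up to complete ring opening
Reagents that add atoms: none
Why: The electron-rich diene 9 (largest HOMO coefficient at its unsubstituted C5) and the electron-poor ynone 7 (largest LUMO coefficient at the terminal alkyne carbon) should combine in a normal-demand [4+2] cycloaddition, either concerted and asynchronous or, at the limit, a vinylogous Mukaiyama–Michael addition followed by collapse of the allenolate onto the silyloxocarbenium ion; this forms C2–C3 and C1–C6 and closes the six-membered carbocycle as the bridged adduct 10. Heterolysis of the bridge C–O bond at the bridgehead that carries the silyloxy group, pushed by that oxygen's lone pair, then gives a silyloxocarbenium/alkoxide pair that aromatizes by proton transfer from the second bridgehead carbon, so the former furan oxygen ends as free O3–H and C6 keeps its silyl ether. The closest known reaction type is the cycloaddition of 2-silyloxy- and 2-alkoxyfurans with acetylenic esters and ketones, which opens in the same way to 4-oxygenated phenols. The two bridgehead stereocentres of 10 are racemic and vanish on aromatization, so no stereocontrol is required. The step needs regioselectivity, which polarity matching should secure by pairing furan C5 with the β-carbon of the ynone, so the ketone ends up next to C6 and para to the methyl group; it also needs the silyl group to stay on O6, which the bulk of the triisopropylsilyl group and the non-polar, additive-free medium should secure.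

Step 7
Reactants: 11 2-[5-hydroxy-4-methyl-2-(triisopropylsilyloxy)phenyl]-2-oxoethyl benzoate
Product: 12 2-[5-(methoxymethoxy)-4-methyl-2-(triisopropylsilyloxy)phenyl]-2-oxoethyl benzoate
Conditions: MeOCH2Cl, i-Pr2NEt, CH2Cl2, 0 °C → rt
Reagents that add atoms: chloromethyl methyl ether, COCCl
Why: O-alkylation of the only free phenol (O3) with a reactive α-chloro ether and a hindered amine base (Williamson-type acetal formation); the base is too weak to enolise the α-benzoyloxy ketone to a harmful extent.

Step 8
Reactants: 12 2-[5-(methoxymethoxy)-4-methyl-2-(triisopropylsilyloxy)phenyl]-2-oxoethyl benzoate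
Product: 13 2-[5-(methoxymethoxy)-4-methyl-2-(triisopropylsilyloxy)phenyl]prop-2-en-1-yl benzoate
Conditions: Zn, CH2Br2, TiCl4, THF, −40 → 5 °C (reagent preformed); then 12, CH2Cl2, 0 °C → rt
Reagents that add atoms: dibromomethane, BrCBr
Why: Takai–Lombardo methylenation with the zinc/titanium gem-dimetallic methylene reagent, which is non-basic (no enolisation of the α-benzoyloxy ketone, no acyl transfer) and is known to leave esters, silyl ethers and acetals alone.

Step 9
Reactants: 13 2-[5-(methoxymethoxy)-4-methyl-2-(triisopropylsilyloxy)phenyl]prop-2-en-1-yl benzoate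
Product: 14 2-[2-hydroxy-5-(methoxymethoxy)-4-methylphenyl]prop-2-en-1-yl benzoate
Conditions: Bu4NF, AcOH (1:1), THF, 0 °C; product used directly
Reagents that add atoms: none
Why: Fluoride-induced cleavage of the aryl silyl ether; the acetic acid buffer should deliver the phenol and not the phenoxide, which suppresses benzoyl transfer from the allylic ester and ring closure onto the allylic system.

Step 10
Reactants: 14 2-[2-hydroxy-5-(methoxymethoxy)-4-methylphenyl]prop-2-en-1-yl benzoate
Product: 15 2-[5-(methoxymethoxy)-4-methyl-2-(2-methylpropanoyloxy)phenyl]prop-2-en-1-yl benzoate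
Conditions: i-PrCOCl, Et3N, DMAP (cat.), CH2Cl2, 0 °C
Reagents that add atoms: 2-methylpropanoyl chloride, CC(C)C(=O)Cl
Why: DMAP-catalysed acylation (nucleophilic catalysis through the N-acylpyridinium ion) of the hindered O6 phenol; O3 is masked as its acetal, so only O6 can be acylated.

Step 11
Reactants: 15 2-[5-(methoxymethoxy)-4-methyl-2-(2-methylpropanoyloxy)phenyl]prop-2-en-1-yl benzoate
Product: 16 2-[5-hydroxy-4-methyl-2-(2-methylpropanoyloxy)phenyl]prop-2-en-1-yl benzoate (target)
Conditions: ZnBr2, n-PrSH, CH2Cl2, 0 °C → rt, under argon, short reaction time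
Reagents that add atoms: none
Why: Lewis-acid-assisted thiolysis of the aryl methoxymethyl ether (ZnBr2 activates the acetal and the thiol takes up the methoxymethyl group); these fast, non-hydrolytic conditions should spare the aryl isobutyrate, the allylic benzoate and the 1,1-disubstituted alkene.

**Compound list**

1 | glycolic acid | OCC(=O)O | starting material
2 | benzoyl chloride | O=C(Cl)c1ccccc1 | starting material
3 | 2-(benzoyloxy)acetic acid | OC(=O)COC(=O)c1ccccc1 | intermediate
4 | 2-(benzoyloxy)acetyl chloride | ClC(=O)COC(=O)c1ccccc1 | intermediate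
5 | bis(trimethylsilyl)acetylene | C[Si](C)(C)C#C[Si](C)(C)C | starting material
6 | 2-oxo-4-(trimethylsilyl)but-3-yn-1-yl benzoate | C[Si](C)(C)C#CC(=O)COC(=O)c1ccccc1 | intermediate
7 | 2-oxobut-3-yn-1-yl benzoate | C#CC(=O)COC(=O)c1ccccc1 | intermediate
8 | 4-methyl-2(5H)-furanone | CC1=CC(=O)OC1 | starting material
9 | 4-methyl-2-(triisopropylsilyloxy)furan | Cc1coc(O[Si](C(C)C)(C(C)C)C(C)C)c1 | intermediate
10 | 2-oxo-2-[5-methyl-1-(triisopropylsilyloxy)-7-oxabicyclo[2.2.1]hepta-2,5-dien-2-yl]ethyl benzoate (racemic, not isolated) | O=C(COC(=O)c1ccccc1)C1=CC2OC1(O[Si](C(C)C)(C(C)C)C(C)C)C=C2C | intermediate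
11 | 2-[5-hydroxy-4-methyl-2-(triisopropylsilyloxy)phenyl]-2-oxoethyl benzoate | O=C(COC(=O)c1ccccc1)c1cc(O)c(C)cc1O[Si](C(C)C)(C(C)C)C(C)C | intermediate
12 | 2-[5-(methoxymethoxy)-4-methyl-2-(triisopropylsilyloxy)phenyl]-2-oxoethyl benzoate | O=C(COC(=O)c1ccccc1)c1cc(OCOC)c(C)cc1O[Si](C(C)C)(C(C)C)C(C)C | intermediate
13 | 2-[5-(methoxymethoxy)-4-methyl-2-(triisopropylsilyloxy)phenyl]prop-2-en-1-yl benzoate | C=C(COC(=O)c1ccccc1)c1cc(OCOC)c(C)cc1O[Si](C(C)C)(C(C)C)C(C)C | intermediate
14 | 2-[2-hydroxy-5-(methoxymethoxy)-4-methylphenyl]prop-2-en-1-yl benzoate | C=C(COC(=O)c1ccccc1)c1cc(OCOC)c(C)cc1O | intermediate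
15 | 2-[5-(methoxymethoxy)-4-methyl-2-(2-methylpropanoyloxy)phenyl]prop-2-en-1-yl benzoate | C=C(COC(=O)c1ccccc1)c1cc(OCOC)c(C)cc1OC(=O)C(C)C | intermediate
16 | 2-[5-hydroxy-4-methyl-2-(2-methylpropanoyloxy)phenyl]prop-2-en-1-yl benzoate (CNP0245407.0) | C=C(COC(=O)c1ccccc1)c1cc(O)c(C)cc1OC(=O)C(C)C | target

**Step count**

Total: 11 steps. Longest linear sequence: 10 steps (steps 1–4, then 6–11); step 5 is a one-step side branch.

**Steps most likely to fail, with fallbacks**

Step 6. The addition may stop at an open conjugate adduct without ring closure, or the silyl group may be lost or moved between the two oxygens during ring opening, which would erase the O3/O6 differentiation. The fallback gives up the furan and acylates a preformed hydroquinone ring; it sets out from acid chloride 4 and comes back to the route at 12. Friedel–Crafts acylation of commercial 1,4-dimethoxy-2-methylbenzene with 4 (AlCl3, CH2Cl2, −10 °C, brief) should occur para to the methyl group and give 2-(2,5-dimethoxy-4-methylphenyl)-2-oxoethyl benzoate F1. Oxidative demethylation (AgO, 6 M HNO3, dioxane) should give the acylquinone 2-(4-methyl-3,6-dioxocyclohexa-1,4-dien-1-yl)-2-oxoethyl benzoate F2, which is reduced at once (Na2S2O4, EtOAc/H2O) to 2-(2,5-dihydroxy-4-methylphenyl)-2-oxoethyl benzoate F3. Because O6–H is hydrogen-bonded to the ketone, MeOCH2Cl/i-Pr2NEt should protect only O3 and give 2-[2-hydroxy-5-(methoxymethoxy)-4-methylphenyl]-2-oxoethyl benzoate F4. Silylation of O6 (i-Pr3SiOTf, 2,6-lutidine, CH2Cl2, 0 °C) then gives 12. Strong base is avoided while O6–H is free next to the α-benzoyloxy ketone.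

Step 8. Low-valent titanium or zinc may reductively remove the α-benzoyloxy group or couple the aryl ketone, and addition to the carbonyl flanked by the ortho silyloxy group may be slow. The fallback is a two-stage Peterson olefination; it sets out from 12 and comes back at 13. Addition of Me3SiCH2MgCl premixed with anhydrous CeCl3 (THF, −78 °C), a small and non-basic organocerium nucleophile that attacks the ketone much faster than the ester, should give racemic 2-hydroxy-2-[5-(methoxymethoxy)-4-methyl-2-(triisopropylsilyloxy)phenyl]-3-(trimethylsilyl)propyl benzoate F5. Acid-induced anti-elimination of the β-hydroxysilane (camphorsulfonic acid cat., CH2Cl2, 0 °C) then gives 13.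

Step 4. Under the basic, protic desilylation the liberated ynone may take up methanol in a conjugate addition, and the benzoate may be methanolysed. The fallback forms the terminal ynone directly by cross-coupling under neutral conditions; it sets out from acid chloride 4 and comes back at 7, replacing steps 3 and 4. Acyl Stille coupling of 4 with ethynyltributylstannane (PdCl2(PPh3)2 cat., reduced in the flask to zerovalent palladium, 1,2-dichloroethane, 50 °C) should give 7 without base or alcohol. This fallback makes no new compound (F0).

**Further compounds**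

F1 | step 6 | 2-(2,5-dimethoxy-4-methylphenyl)-2-oxoethyl benzoate | O=C(COC(=O)c1ccccc1)c1cc(OC)c(C)cc1OC
F2 | step 6 | 2-(4-methyl-3,6-dioxocyclohexa-1,4-dien-1-yl)-2-oxoethyl benzoate | O=C(COC(=O)c1ccccc1)C1=CC(=O)C(C)=CC1=O
F3 | step 6 | 2-(2,5-dihydroxy-4-methylphenyl)-2-oxoethyl benzoate | O=C(COC(=O)c1ccccc1)c1cc(O)c(C)cc1O
F4 | step 6 | 2-[2-hydroxy-5-(methoxymethoxy)-4-methylphenyl]-2-oxoethyl benzoate | O=C(COC(=O)c1ccccc1)c1cc(OCOC)c(C)cc1O
F5 | step 8 | 2-hydroxy-2-[5-(methoxymethoxy)-4-methyl-2-(triisopropylsilyloxy)phenyl]-3-(trimethylsilyl)propyl benzoate (racemic) | C[Si](C)(C)CC(O)(COC(=O)c1ccccc1)c1cc(OCOC)c(C)cc1O[Si](C(C)C)(C(C)C)C(C)C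
F0 | step 4 | none | none
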